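**Retrosynthetic overview**

1. Endgame: the C9 acetate, the silyl ethers and the C13=C14 bond (ketone dehydrogenation) are adjusted last; the γ-lactone (O7, C19, C17, C8) is closed by an intramolecular Reformatsky addition of C17 to a C8 ketone.
2. The ten-membered ring (C1 to C10) is closed at C4–C5 by a B-alkyl Suzuki–Miyaura macrocyclisation of a C2 vinyl carbinol onto a (Z)-C5 iodoalkene.
3. The six-membered ring (C1, C10, C11, C12, C13, C14) is closed by forming C10–C11 in an α-ketol (acyloin) ring enlargement of a 1-acetylcyclopentanol: C10 shifts from C12 to C11, which inserts C11 into the ring. The enabling feature is that C11 is a tertiary carbinol (OH, C20 methyl) bonded directly to the C12 ketone inside that ring.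
4. The cyclopentanone is assembled in one pot from 3-methylcyclopent-2-enone (C1, C10, C12 to C15), an alkenylalane (C2) and a D-erythrose-derived ynal (C5 to C9, C16), whose stereocenters become C7 and steer C9 and C10.
5. Ring order: temporary cyclopentane, then six-membered carbocycle, then ten-membered carbocycle, then lactone.

Key step: step 9

Remark (labels): C1 to C20 are the skeletal carbons of the target: C1 quaternary ring-fusion carbon (C15 methyl), C2 butanoate carbon, C5=C6 ring alkene (C16 methyl), C7 lactone O–CH, C8 and C11 tertiary carbinols, C9 acetate carbon, C10 ring-fusion CH, C12 ketone, C13=C14 enone alkene, C17 (C18 methyl) and C19 lactone carbons, C20 methyl on C11.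

Remark (chemistry): 2,3-O-isopropylidene-D-erythrofuranose is taken as a commercial chiral-pool material; 2-bromopropanoyl bromide is used as the racemate because its stereocenter is lost in the zinc enolate of step 19.

**Route**

Step 1
Reactants: 1 2,3-O-isopropylidene-D-erythrofuranose
Product: 2 ((4R,5S)-5-ethynyl-2,2-dimethyl-1,3-dioxolan-4-yl)methanol
Conditions: dimethyl (1-diazo-2-oxopropyl)phosphonate, K2CO3, MeOH, 0 °C to rt
Reagents that add atoms: dimethyl (1-diazo-2-oxopropyl)phosphonate, CC(=O)C(=[N+]=[N-])P(=O)(OC)OC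
Why: Seyferth–Gilbert homologation in the Ohira–Bestmann form converts the open-chain aldehyde tautomer of the lactol into the terminal alkyne (the new carbon is C5), and both stereocenters (the later C7 and the temporary C8) come unchanged from D-erythrose.

Step 2
Reactants: 2 ((4R,5S)-5-ethynyl-2,2-dimethyl-1,3-dioxolan-4-yl)methanol
Product: 3 ((4R,5S)-2,2-dimethyl-5-(prop-1-yn-1-yl)-1,3-dioxolan-4-yl)methanol
Conditions: n-BuLi (2.1 equiv), THF, −78 °C; MeI (1.05 equiv), −78 to 0 °C
Reagents that add atoms: iodomethane, CI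
Why: Alkylation of the lithium acetylide within the dianion gives C-methylation (C16), because the lithium alkoxide is a far poorer nucleophile toward iodomethane in THF.

Step 3
Reactants: 3 ((4R,5S)-2,2-dimethyl-5-(prop-1-yn-1-yl)-1,3-dioxolan-4-yl)methanol
Product: 4 (4S,5S)-2,2-dimethyl-5-(prop-1-yn-1-yl)-1,3-dioxolane-4-carbaldehyde
Conditions: Dess–Martin periodinane, NaHCO3, CH2Cl2, 0 °C; used at once
Reagents that add atoms: none
Why: Dess–Martin oxidation of the primary alcohol under buffered, non-basic conditions should give the α-alkoxy aldehyde without epimerisation of the cis-dioxolane.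

Step 4
Reactants: 5 hex-1-yne
Product: 6 (E)-hex-1-en-1-yl(diisobutyl)alane (used as hexane solution)
Conditions: i-Bu2AlH, hexane, 55 °C
Reagents that add atoms: diisobutylaluminium hydride, CC(C)C[AlH]CC(C)C
Why: Syn-hydroalumination of the terminal alkyne places aluminium on the terminal carbon and gives the (E)-alkenylalane, whose alkenyl group transfers in preference to isobutyl.

Step 5
Reactants: 7 3-methylcyclopent-2-en-1-one; 6 (E)-hex-1-en-1-yl(diisobutyl)alane; 4 (4S,5S)-2,2-dimethyl-5-(prop-1-yn-1-yl)-1,3-dioxolane-4-carbaldehyde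
Product: 9 aldol adduct (3-hexenyl-3-methylcyclopentanone with the C9 carbinol chain on C10), via aluminium enolate 8 (not isolated)
Conditions: Cu(OTf)2 (5 mol %), chiral sulfonate-bearing N-heterocyclic carbene ligand (as imidazolinium salt, 5 mol %), THF, −78 °C; then 4, −78 °C; aq. sodium potassium tartrate
Reagents that add atoms: none
Why: Copper-catalysed asymmetric conjugate addition of the alkenylalane (catalyst control, ligand enantiomer chosen for delivery to the face shown) creates the quaternary C1, and the regiodefined aluminium enolate then adds to 4 through a Zimmerman–Traxler chair on the Felkin–Anh face of the aldehyde (anti to its α-C–O bond), so that 9-OH is anti both to the C10–C1 bond and to O8 and the side chain on C10 ends cis to the C15 methyl.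

Step 6
Reactants: 9 aldol adduct
Product: 10 9-O-tert-butyldimethylsilyl ether of 9
Conditions: TBSOTf, 2,6-lutidine, CH2Cl2, −78 °C
Reagents that add atoms: tert-butyldimethylsilyl triflate, CC(C)(C)[Si](C)(C)OS(=O)(=O)C(F)(F)F
Why: Low-temperature silylation of the β-hydroxy ketone protects O9 and suppresses retro-aldol cleavage in the following organolithium step.

Step 7
Reactants: 10 9-O-tert-butyldimethylsilyl ether of 9
Product: 12 1-acetylcyclopentan-1-ol (α-ketol), via enol ether carbinol 11 (not isolated)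
Conditions: ethyl vinyl ether, t-BuLi, THF, −78 to 0 °C; then 10, −78 °C; then 0.5 M aq. HCl, THF, 0 °C
Reagents that add atoms: 1-ethoxyvinyllithium (made in the flask), [Li]C(=C)OCC; water, O
Why: The acyl anion equivalent 1-ethoxyvinyllithium adds to the ketone anti to the large side chain on the adjacent C10, which places the new 12-hydroxyl cis to that chain, and dilute acid hydrolyses only the enol ether to the methyl ketone (C11, C20).

Step 8
Reactants: 12 1-acetylcyclopentan-1-ol (α-ketol)
Product: 13 12-O-triethylsilyl ether of 12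
Conditions: Et3SiOTf, 2,6-lutidine, CH2Cl2, −40 to 0 °C
Reagents that add atoms: triethylsilyl triflate, CC[Si](CC)(CC)OS(=O)(=O)C(F)(F)F
Why: Silyl triflate silylation of the hindered tertiary hydroxyl removes the possibility of chelation between O12 and the acetyl oxygen in the next step.

Step 9
Reactants: 13 12-O-triethylsilyl ether of 12
Product: 14 ring-enlarged 2-methyl-2-(triethylsilyloxy)cyclohexanone (C12 ketone, C11 silyloxy carbinol)
Conditions: MeAl(OAr)2 (Ar = 4-bromo-2,6-di-tert-butylphenyl, 20 mol %), CH2Cl2, −78 to −20 °C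
Reagents that add atoms: none
Why: The bulky aluminium Lewis acid binds only the acetyl oxygen; C10 then shifts with its bonding pair from C12 to C11, C12 becomes a silyloxocarbenium ion, and the triethylsilyl group passes from O12 to O11, which frees the catalyst and leaves the C12 ketone. The closest known reaction type is the Lewis-acid-promoted α-ketol ring enlargement of 1-acylcycloalkanols (as in the D-homoannulation of 17-hydroxy-20-keto steroids) and the organoaluminium-catalysed acyloin rearrangement of α-silyloxy carbonyl compounds. The six-membered ring (C1, C10, C11, C12, C13, C14) is closed by a suprafacial 1,2-shift, that is by insertion of C11 between C10 and C12 of the cyclopentane, with retention at C10. C11 is the only new stereocenter: the O12 silyl ether cannot chelate, so the two C–O bonds stay anti in the transition state and C10 adds to the acetyl face that puts the C20 methyl cis to C9 and O11 trans to it, which translates the C12 configuration of step 7 into C11. The step needs migration of C10 and not of C13: under these cationic conditions the more substituted ring carbon should migrate, and the acetyl group lies on the face of C10 that carries only hydrogen. The gain of a less strained cyclohexanone should make the shift irreversible at low temperature.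

Step 10
Reactants: 14 ring-enlarged 2-methyl-2-(triethylsilyloxy)cyclohexanone
Product: 16 C2 aldehyde, via ozonide 15 (not isolated)
Conditions: O3, CH2Cl2, −78 °C (Sudan red end point); PPh3, −78 °C to rt
Reagents that add atoms: ozone, [O-][O+]=O
Why: Ozone cleaves the 1,2-disubstituted alkene far faster than the internal alkyne, and reductive work-up gives the aldehyde at C2.

Step 11
Reactants: 16 C2 aldehyde
Product: 17 (2R)-allylic alcohol (C2 carbinol with C3=C4 vinyl group)
Conditions: Zn(CH=CH2)2, (+)-3-exo-morpholinoisoborneol (10 mol %), toluene, 0 °C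
Reagents that add atoms: divinylzinc, C=C[Zn]C=C
Why: Amino-alcohol-catalysed enantioselective addition of divinylzinc to the α-quaternary aldehyde (Re-face delivery fixed by the ligand, reagent control) gives the (R)-configured C2 carbinol, while the hindered ketone does not react with the organozinc.

Step 12
Reactants: 17 (2R)-allylic alcohol
Product: 18 2-O-butanoate of 17
Conditions: (n-PrCO)2O, DMAP, Et3N, CH2Cl2, rt
Reagents that add atoms: butanoic anhydride, CCCC(=O)OC(=O)CCC
Why: DMAP-catalysed acylation installs the butanoate of the target on the only free hydroxyl.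

Step 13
Reactants: 18 2-O-butanoate of 17
Product: 19 (Z)-vinylsilane (SiEt3 on C5)
Conditions: Et3SiH, [Cp*Ru(MeCN)3]PF6 (3 mol %), CH2Cl2, 0 °C to rt
Reagents that add atoms: triethylsilane, CC[SiH](CC)CC
Why: Ruthenium-catalysed trans-hydrosilylation of the internal alkyne places silicon on C5, the alkyne carbon remote from the propargylic oxygen, and hydrogen anti to it on C6, which gives the (Z)-vinylsilane and leaves the terminal alkene untouched.

Step 14
Reactants: 19 (Z)-vinylsilane
Product: 20 (Z)-vinyl iodide (iodine on C5, cis to C7)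
Conditions: N-iodosuccinimide, 2,6-lutidine, (CF3)2CHOH, 0 °C
Reagents that add atoms: N-iodosuccinimide, O=C1CCC(=O)N1I
Why: Iododesilylation by electrophilic ipso-substitution proceeds with retention, so that iodine on C5 stays cis to C7.

Step 15
Reactants: 20 (Z)-vinyl iodide
Product: 22 bicyclic ten-membered-ring ketone (7,8-O-isopropylidene), via alkylborane 21 (not isolated)
Conditions: 9-BBN, THF, rt; then Pd(dppf)Cl2 (10 mol %), AsPh3, Cs2CO3, DMF/THF/H2O, 50 °C, slow addition (final 1 mM)
Reagents that add atoms: none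
Why: 9-BBN hydroborates the monosubstituted alkene at C4 in preference to the hindered ketone and the esters, and the intramolecular B-alkyl Suzuki–Miyaura coupling with the iodoalkene under slow addition closes the ten-membered ring with retention of the (Z)-geometry at C5=C6.

Step 16
Reactants: 22 bicyclic ten-membered-ring ketone (7,8-O-isopropylidene)
Product: 23 7,8-diol
Conditions: AcOH/THF/H2O (3:1:1), 40 °C
Reagents that add atoms: none
Why: Aqueous acetic acid hydrolyses the dioxolane, while the hindered secondary and tertiary silyl ethers are expected to survive.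

Step 17
Reactants: 23 7,8-diol
Product: 24 7-O-(2-bromopropanoyl) ester
Conditions: 2-bromopropanoyl bromide (1.1 equiv), pyridine, CH2Cl2, −40 °C
Reagents that add atoms: 2-bromopropanoyl bromide, CC(Br)C(Br)=O
Why: The allylic 7-hydroxyl is acylated in preference to the 8-hydroxyl, which is shielded by the neighbouring silyloxy-bearing C9.

Step 18
Reactants: 24 7-O-(2-bromopropanoyl) ester
Product: 25 C8 ketone
Conditions: Dess–Martin periodinane, NaHCO3, CH2Cl2, 0 °C
Reagents that add atoms: none
Why: Dess–Martin oxidation under buffered conditions converts the remaining secondary alcohol into the C8 ketone without epimerising the acidic C7.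

Step 19
Reactants: 25 C8 ketone
Product: 27 γ-lactone with free tertiary 8-hydroxyl, via zinc enolate 26 (not isolated)
Conditions: Zn (activated with Me3SiCl), THF, 0 °C to rt; aq. NH4Cl
Reagents that add atoms: none
Why: Intramolecular Reformatsky reaction: zinc inserts into the C–Br bond and the zinc enolate adds to the C8 ketone in a chelated five-membered ring closure through the conformer with C6 anti to C9, which sets the 8-hydroxyl cis to C6 on the lactone, and the enolisable C17 is expected to settle with its methyl trans to C9.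

Step 20
Reactants: 27 γ-lactone with free tertiary 8-hydroxyl
Product: 28 C13=C14 enone
Conditions: IBX, DMSO/fluorobenzene, 65 °C
Reagents that add atoms: none
Why: IBX-mediated dehydrogenation of the ketone through its enol can only occur toward C13 because C11 is quaternary, which gives the C13=C14 enone.

Step 21
Reactants: 28 C13=C14 enone
Product: 29 8,9,11-triol
Conditions: HF·pyridine, pyridine, THF, 0 °C to rt
Reagents that add atoms: none
Why: Fluoride cleaves both silyl ethers and leaves the esters and the lactone intact.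

Step 22
Reactants: 29 8,9,11-triol
Product: 30 CNP0346936.2 (target)
Conditions: Ac2O, pyridine, DMAP (cat.), CH2Cl2, 0 °C
Reagents that add atoms: acetic anhydride, CC(=O)OC(C)=O
Why: Acetylation of the secondary 9-hydroxyl; the tertiary hydroxyls at C8 and C11 should not react under these conditions.

**Compound list**

1 | 2,3-O-isopropylidene-D-erythrofuranose, (3aR,6aR)-2,2-dimethyltetrahydrofuro[3,4-d][1,3]dioxol-4-ol, anomeric mixture | OC1OC[C@H]2OC(C)(C)O[C@@H]12 | starting material
2 | ((4R,5S)-5-ethynyl-2,2-dimethyl-1,3-dioxolan-4-yl)methanol | OC[C@H]1OC(C)(C)O[C@H]1C#C | intermediate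
3 | ((4R,5S)-2,2-dimethyl-5-(prop-1-yn-1-yl)-1,3-dioxolan-4-yl)methanol | OC[C@H]1OC(C)(C)O[C@H]1C#CC | intermediate
4 | (4S,5S)-2,2-dimethyl-5-(prop-1-yn-1-yl)-1,3-dioxolane-4-carbaldehyde (cis-dioxolane; C9 aldehyde, C8, C7) | O=C[C@H]1OC(C)(C)O[C@H]1C#CC | intermediate
5 | hex-1-yne | C#CCCCC | starting material
6 | (E)-hex-1-en-1-yl(diisobutyl)alane | CCCC/C=C/[Al](CC(C)C)CC(C)C | intermediate
7 | 3-methylcyclopent-2-en-1-one | CC1=CC(=O)CC1 | starting material
8 | diisobutylaluminium enolate of 3-[(E)-hex-1-enyl]-3-methylcyclopentanone (C1 set) | CCCC/C=C/[C@@]1(C)CCC(O[Al](CC(C)C)CC(C)C)=C1 | intermediate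
9 | 3-[(E)-hex-1-enyl]-2-{hydroxy[cis-2,2-dimethyl-5-(prop-1-ynyl)-1,3-dioxolan-4-yl]methyl}-3-methylcyclopentan-1-one; C15 methyl and the C10 side chain cis on the ring, 9-OH anti to C1 and to O8 | CCCC/C=C/[C@@]1(C)CCC(=O)[C@@H]1[C@@H](O)[C@H]2OC(C)(C)O[C@H]2C#CC | intermediate
10 | 9-O-tert-butyldimethylsilyl ether of 9 | CCCC/C=C/[C@@]1(C)CCC(=O)[C@@H]1[C@@H](O[Si](C)(C)C(C)(C)C)[C@H]2OC(C)(C)O[C@H]2C#CC | intermediate
11 | 1-(1-ethoxyvinyl)cyclopentan-1-ol from 10; 12-OH cis to the C9 side chain | CCCC/C=C/[C@@]1(C)CC[C@@](O)(C(=C)OCC)[C@@H]1[C@@H](O[Si](C)(C)C(C)(C)C)[C@H]2OC(C)(C)O[C@H]2C#CC | intermediate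
12 | 1-acetylcyclopentan-1-ol (α-ketol); 12-OH cis to the C9 side chain, acetyl trans | CCCC/C=C/[C@@]1(C)CC[C@@](O)(C(C)=O)[C@@H]1[C@@H](O[Si](C)(C)C(C)(C)C)[C@H]2OC(C)(C)O[C@H]2C#CC | intermediate
13 | 12-O-triethylsilyl ether of 12 | CCCC/C=C/[C@@]1(C)CC[C@@](O[Si](CC)(CC)CC)(C(C)=O)[C@@H]1[C@@H](O[Si](C)(C)C(C)(C)C)[C@H]2OC(C)(C)O[C@H]2C#CC | intermediate
14 | ring-enlarged cyclohexanone: C12 ketone, C11 bearing the C20 methyl (cis to the C9 chain) and OSiEt3 (trans), C1 and C10 as in 9 | CCCC/C=C/[C@@]1(C)CCC(=O)[C@@](C)(O[Si](CC)(CC)CC)[C@@H]1[C@@H](O[Si](C)(C)C(C)(C)C)[C@H]2OC(C)(C)O[C@H]2C#CC | intermediate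
15 | ozonide (3-butyl-1,2,4-trioxolan-5-yl on C1) of 14 | CCCCC3OOC(O3)[C@@]1(C)CCC(=O)[C@@](C)(O[Si](CC)(CC)CC)[C@@H]1[C@@H](O[Si](C)(C)C(C)(C)C)[C@H]2OC(C)(C)O[C@H]2C#CC | intermediate
16 | C2 aldehyde (formyl group on C1) | O=C[C@@]1(C)CCC(=O)[C@@](C)(O[Si](CC)(CC)CC)[C@@H]1[C@@H](O[Si](C)(C)C(C)(C)C)[C@H]2OC(C)(C)O[C@H]2C#CC | intermediate
17 | (2R)-1-hydroxyprop-2-enyl compound (C2 carbinol, C3=C4 vinyl) | C=C[C@@H](O)[C@@]1(C)CCC(=O)[C@@](C)(O[Si](CC)(CC)CC)[C@@H]1[C@@H](O[Si](C)(C)C(C)(C)C)[C@H]2OC(C)(C)O[C@H]2C#CC | intermediate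
18 | 2-O-butanoate of 17 | CCCC(=O)O[C@H](C=C)[C@@]1(C)CCC(=O)[C@@](C)(O[Si](CC)(CC)CC)[C@@H]1[C@@H](O[Si](C)(C)C(C)(C)C)[C@H]2OC(C)(C)O[C@H]2C#CC | intermediate
19 | (Z)-vinylsilane: C6H=C5(CH3)SiEt3 on C7, silicon cis to C7 | CCCC(=O)O[C@H](C=C)[C@@]1(C)CCC(=O)[C@@](C)(O[Si](CC)(CC)CC)[C@@H]1[C@@H](O[Si](C)(C)C(C)(C)C)[C@H]2OC(C)(C)O[C@H]2/C=C(/C)[Si](CC)(CC)CC | intermediate
20 | (Z)-vinyl iodide: C6H=C5(CH3)I on C7, iodine cis to C7 | CCCC(=O)O[C@H](C=C)[C@@]1(C)CCC(=O)[C@@](C)(O[Si](CC)(CC)CC)[C@@H]1[C@@H](O[Si](C)(C)C(C)(C)C)[C@H]2OC(C)(C)O[C@H]2/C=C(/C)I | intermediate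
21 | B-alkyl-9-borabicyclo[3.3.1]nonane (boron on C4) of 20 | CCCC(=O)O[C@H](CCB3C4CCCC3CCC4)[C@@]1(C)CCC(=O)[C@@](C)(O[Si](CC)(CC)CC)[C@@H]1[C@@H](O[Si](C)(C)C(C)(C)C)[C@H]2OC(C)(C)O[C@H]2/C=C(/C)I | intermediate
22 | bicyclic ten-membered-ring compound: 2-butanoate, (5Z)-alkene, 7,8-O-isopropylidene, 9-O-TBS, 11-O-SiEt3, 12-ketone | CCCC(=O)O[C@@H]1CC/C(C)=C\[C@@H]2OC(C)(C)O[C@@H]2[C@H](O[Si](C)(C)C(C)(C)C)[C@@H]3[C@]1(C)CCC(=O)[C@@]3(C)O[Si](CC)(CC)CC | intermediate
23 | 7,8-diol from 22 | CCCC(=O)O[C@@H]1CC/C(C)=C\[C@H](O)[C@H](O)[C@H](O[Si](C)(C)C(C)(C)C)[C@@H]2[C@]1(C)CCC(=O)[C@@]2(C)O[Si](CC)(CC)CC | intermediate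
24 | 7-O-(2-bromopropanoyl) ester of 23 (both epimers at the brominated carbon) | CCCC(=O)O[C@@H]1CC/C(C)=C\[C@H](OC(=O)C(C)Br)[C@H](O)[C@H](O[Si](C)(C)C(C)(C)C)[C@@H]2[C@]1(C)CCC(=O)[C@@]2(C)O[Si](CC)(CC)CC | intermediate
25 | C8 ketone from 24 | CCCC(=O)O[C@@H]1CC/C(C)=C\[C@H](OC(=O)C(C)Br)C(=O)[C@H](O[Si](C)(C)C(C)(C)C)[C@@H]2[C@]1(C)CCC(=O)[C@@]2(C)O[Si](CC)(CC)CC | intermediate
26 | bromozinc ester enolate of 25 | CCCC(=O)O[C@@H]1CC/C(C)=C\[C@H](OC(O[Zn]Br)=CC)C(=O)[C@H](O[Si](C)(C)C(C)(C)C)[C@@H]2[C@]1(C)CCC(=O)[C@@]2(C)O[Si](CC)(CC)CC | intermediate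
27 | γ-lactone (O7–C19–C17–C8) with tertiary 8-OH cis to C6 and to the C18 methyl; 9-O-TBS, 11-O-SiEt3, 12-ketone | CCCC(=O)O[C@@H]1CC/C(C)=C\[C@@H]2OC(=O)[C@H](C)[C@@]2(O)[C@H](O[Si](C)(C)C(C)(C)C)[C@@H]3[C@]1(C)CCC(=O)[C@@]3(C)O[Si](CC)(CC)CC | intermediate
28 | C13=C14 enone from 27 | CCCC(=O)O[C@@H]1CC/C(C)=C\[C@@H]2OC(=O)[C@H](C)[C@@]2(O)[C@H](O[Si](C)(C)C(C)(C)C)[C@@H]3[C@]1(C)C=CC(=O)[C@@]3(C)O[Si](CC)(CC)CC | intermediate
29 | 8,9,11-triol (9-deacetyl target) | CCCC(=O)O[C@@H]1CC/C(C)=C\[C@@H]2OC(=O)[C@H](C)[C@@]2(O)[C@H](O)[C@@H]3[C@]1(C)C=CC(=O)[C@@]3(C)O | intermediate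
30 | CNP0346936.2 | CCCC(=O)O[C@@H]1CC/C(C)=C\[C@@H]2OC(=O)[C@H](C)[C@@]2(O)[C@H](OC(C)=O)[C@@H]2[C@]1(C)C=CC(=O)[C@@]2(C)O | target

**Step count and risks**

Total step count: 22. Longest linear sequence: 21 steps (1 to 4 in three steps, then steps 5 to 22).

Steps most likely to fail:

Step 9. Migration of the other ring carbon (C13) or reaction through the rotamer with the two oxygens syn would give the constitutional isomer or the C11 epimer. The fallback sets out from 10. Addition of 1-(phenylseleno)ethyllithium (from 1,1-bis(phenylseleno)ethane and n-BuLi, THF, −78 °C) gives the β-hydroxy selenide F1. AgBF4 on Al2O3 in CH2Cl2 triggers the selenium-assisted semipinacol ring enlargement, in which the more substituted carbon C10 migrates, to the 2-methylcyclohexanone F2. Thermodynamic silylation (Et3SiCl, NaI, Et3N, MeCN) gives the tetrasubstituted triethylsilyl enol ether F3. Rubottom oxidation with dimethyldioxirane at −78 °C should attack C11 anti to the C9 side chain and move the silyl group to O11, which comes back to the route at 14.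

Step 15. Ring closure of the strained ten-membered ring may be slower than intermolecular coupling (oligomers) or protodeboronation of the alkylborane. The fallback sets out from 20. Stille coupling with tributyl(vinyl)stannane (Pd(PPh3)4, CuI, DMF) gives the diene F4. Ring-closing metathesis with the second-generation Grubbs catalyst under high dilution closes the ring at C3=C4 to the cyclic 3,5-diene F5. Diimide (from 2-nitrobenzenesulfonyl hydrazide and Et3N) should reduce the disubstituted C3=C4 bond and leave the trisubstituted C5=C6 bond, which comes back to the route at 22.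

Step 19. Zinc may reduce the α-acyloxy ketone or cause loss of the acyloxy group in competition with enolate formation, and facial selectivity at C8 may be poor. The fallback sets out from 23. Selective silylation of the allylic 7-hydroxyl (Et3SiCl, imidazole, −20 °C) gives the 7-O-triethylsilyl ether F6. Dess–Martin oxidation gives the C8 ketone F7. Intermolecular Reformatsky addition of the zinc enolate of methyl 2-bromopropanoate (Zn, THF), under chelation by the flanking silyloxy groups, gives the tertiary alcohol F8. PPTS in MeOH removes the 7-O-silyl group, and the freed hydroxyl closes the lactone with loss of methanol, which comes back to the route at 27.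

Further compounds
F1 | step 9 | β-hydroxy selenide: 1-[1-(phenylseleno)ethyl]cyclopentan-1-ol from 10 | CCCC/C=C/[C@@]1(C)CC[C@@](O)(C(C)[Se]c2ccccc2)[C@@H]1[C@@H](O[Si](C)(C)C(C)(C)C)[C@H]2OC(C)(C)O[C@H]2C#CC
F2 | step 9 | ring-enlarged 2-methylcyclohexanone (C11–H, both epimers) | CCCC/C=C/[C@@]1(C)CCC(=O)C(C)[C@@H]1[C@@H](O[Si](C)(C)C(C)(C)C)[C@H]2OC(C)(C)O[C@H]2C#CC
F3 | step 9 | triethylsilyl enol ether (C11=C12) of F2 | CCCC/C=C/[C@@]1(C)CCC(O[Si](CC)(CC)CC)=C(C)[C@@H]1[C@@H](O[Si](C)(C)C(C)(C)C)[C@H]2OC(C)(C)O[C@H]2C#CC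
F4 | step 15 | diene from 20 (vinyl group on C5 in place of iodine) | CCCC(=O)O[C@H](C=C)[C@@]1(C)CCC(=O)[C@@](C)(O[Si](CC)(CC)CC)[C@@H]1[C@@H](O[Si](C)(C)C(C)(C)C)[C@H]2OC(C)(C)O[C@H]2/C=C(/C)C=C
F5 | step 15 | ten-membered cyclic 3,5-diene (3,4-didehydro-22) | CCCC(=O)O[C@@H]1C=C/C(C)=C\[C@@H]2OC(C)(C)O[C@@H]2[C@H](O[Si](C)(C)C(C)(C)C)[C@@H]3[C@]1(C)CCC(=O)[C@@]3(C)O[Si](CC)(CC)CC
F6 | step 19 | 7-O-triethylsilyl ether of 23 | CCCC(=O)O[C@@H]1CC/C(C)=C\[C@H](O[Si](CC)(CC)CC)[C@H](O)[C@H](O[Si](C)(C)C(C)(C)C)[C@@H]2[C@]1(C)CCC(=O)[C@@]2(C)O[Si](CC)(CC)CC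
F7 | step 19 | C8 ketone from F6 | CCCC(=O)O[C@@H]1CC/C(C)=C\[C@H](O[Si](CC)(CC)CC)C(=O)[C@H](O[Si](C)(C)C(C)(C)C)[C@@H]2[C@]1(C)CCC(=O)[C@@]2(C)O[Si](CC)(CC)CC
F8 | step 19 | Reformatsky adduct: C8 tertiary alcohol bearing the methyl propanoate unit (C17, C18, C19) | CCCC(=O)O[C@@H]1CC/C(C)=C\[C@H](O[Si](CC)(CC)CC)[C@@](O)([C@@H](C)C(=O)OC)[C@H](O[Si](C)(C)C(C)(C)C)[C@@H]2[C@]1(C)CCC(=O)[C@@]2(C)O[Si](CC)(CC)CC
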